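The route rests on disconnecting the N1–C2 bond of the piperidine. C2 is the benzylic carbon on C8 of ring A, flanked by the C7 hydroxyl and by O1, which is still a free phenol before the pyranone is built. Two-electron anodic oxidation of an open-chain 2-alkylresorcinol should therefore unmask an ortho-quinone methide whose electrophilic terminus is this very carbon. A tethered carbamate nitrogen adds to it under a chiral phosphoric acid, so one operation forms the C–N bond, the piperidine ring and the R stereocentre. The precursor is a 2-(5-aminopentyl)-5-methoxyresorcinol with both phenols free and the nitrogen carried as its benzyl carbamate; the flavone is annulated afterwards without acid.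

Key step: step 6

Assumption: the sense of induction of the phosphoric acid in step 6 cannot be derived reliably in advance; one calibration run would settle the choice of enantiomer.

Step 1
Reactants: 1 5-methoxyresorcinol; 2 chloromethyl methyl ether
Product: 3 1-methoxy-3,5-bis(methoxymethoxy)benzene
Conditions: NaH (2.4 equiv), DMF, 0 °C; then MOMCl (2.4 equiv), 0 °C to rt
Reagents that add atoms: chloromethyl methyl ether (compound 2), COCCl
Why: Williamson-type O-alkylation of the bis-phenoxide by the highly reactive α-chloro ether should give the bis-acetal, and MOM is chosen because it is a strong chelating director for the ortho-lithiation that follows.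

Step 2
Reactants: 3 1-methoxy-3,5-bis(methoxymethoxy)benzene; 4 1-bromo-5-chloropentane
Product: 6 2-(5-chloropentyl)-5-methoxy-1,3-bis(methoxymethoxy)benzene, via aryllithium 5 (not isolated)
Conditions: n-BuLi (1.1 equiv), THF, 0 °C; then 1-bromo-5-chloropentane (1.5 equiv), 0 °C to rt
Reagents that add atoms: 1-bromo-5-chloropentane (compound 4), ClCCCCCBr
Why: Directed ortho-metalation should occur at the ring carbon flanked by both chelating OMOM groups in preference to the positions next to OMe, and the aryllithium then displaces bromide in an SN2 alkylation far faster than chloride.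

Step 3
Reactants: 6 2-(5-chloropentyl)-5-methoxy-1,3-bis(methoxymethoxy)benzene; 7 sodium azide
Product: 8 2-(5-azidopentyl)-5-methoxy-1,3-bis(methoxymethoxy)benzene
Conditions: NaN3 (1.5 equiv), NaI (10 mol%), DMF, 70 °C
Reagents that add atoms: sodium azide (compound 7), [N-]=[N+]=[N-].[Na+]
Why: SN2 displacement of the primary chloride by azide, assisted by in situ Finkelstein exchange, installs the nitrogen with no possibility of over-alkylation.

Step 4
Reactants: 8 2-(5-azidopentyl)-5-methoxy-1,3-bis(methoxymethoxy)benzene; 9 benzyl chloroformate
Product: 11 benzyl N-[5-[4-methoxy-2,6-bis(methoxymethoxy)phenyl]pentyl]carbamate, via primary amine 10 (not isolated)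
Conditions: H2 (1 atm), Pd/C (10 wt% Pd), THF, rt; filtration; then CbzCl (1.1 equiv), aq. NaHCO3, 0 °C
Reagents that add atoms: benzyl chloroformate (compound 9), O=C(Cl)OCc1ccccc1
Why: Catalytic hydrogenation reduces the alkyl azide to the amine with loss of N2 while the aryl MOM ethers are inert, and Schotten–Baumann acylation of the filtered amine solution should give the carbamate.

Step 5
Reactants: 11 benzyl N-[5-[4-methoxy-2,6-bis(methoxymethoxy)phenyl]pentyl]carbamate
Product: 12 benzyl N-[5-(2,6-dihydroxy-4-methoxyphenyl)pentyl]carbamate
Conditions: aq. HCl (3 M, cat.), MeOH, 45 °C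
Reagents that add atoms: none
Why: Acid-catalysed transacetalisation with methanol releases both phenols as dimethoxymethane is formed, under conditions that the benzyl carbamate and the aryl methyl ether tolerate and at a stage where no stereocentre is present.

Step 6
Reactants: 12 benzyl N-[5-(2,6-dihydroxy-4-methoxyphenyl)pentyl]carbamate
Product: 14 benzyl (R)-2-(2,6-dihydroxy-4-methoxyphenyl)piperidine-1-carboxylate, via ortho-quinone methide 13 (not isolated)
Conditions: undivided cell, graphite anode, Pt cathode, constant current to about 2 F per mol, 3,3'-bis(2,4,6-triisopropylphenyl)-1,1'-binaphthyl-2,2'-diyl hydrogen phosphate (10 mol%) of the handedness that delivers the R product, n-Bu4NPF6 (0.1 M), CH2Cl2/HFIP (9:1), 0.02 M, −20 °C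
Reagents that add atoms: none
Why: Proposed new method: the resorcinol is the most easily oxidised group, so the anode should remove two electrons and two protons from it (phenol to phenoxonium ion, then loss of the benzylic proton) to give ortho-quinone methide 13 while protons are reduced to H2 at the cathode, and any 2-alkenylresorcinol tautomer should be returned to 13 by the acid. The closest known reaction types are anodic benzylic C–H amination of electron-rich alkylarenes in fluorinated alcohol media and chiral-phosphoric-acid-catalysed enantioselective additions to ortho-quinone methides generated from ortho-hydroxybenzyl alcohols; the new element is their merger on a non-stabilised alkyl quinone methide with a carbamate nucleophile. The piperidine closes by 6-exo-trig aza-Michael addition of the carbamate N–H to the exocyclic methide carbon, which restores the aromatic ring and is the only closure that the five-carbon tether permits. The C2 stereocentre is set by the catalyst alone: its acidic O–H binds the methide carbonyl oxygen and its P=O accepts the carbamate N–H, so that the 2,4,6-triisopropylphenyl walls leave one enantioface of the planar methide open to nitrogen, and the degenerate proton shift between the two ring oxygens makes the methide geometry immaterial. The step needs a single quinone methide and a product that is not oxidised again: the para position carries OMe so no para-quinone methide can form, the two hydroxyls are symmetry-equivalent so either gives 13, and in 14 the benzylic C–H is expected to lie in the arene plane between the two ortho oxygens, out of alignment with the π system. Low temperature, a largely non-ionising solvent and a charge limit are meant to suppress the uncatalysed cyclisation and acid-promoted reopening of the benzylic C–N bond.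

Step 7
Reactants: 14 benzyl (R)-2-(2,6-dihydroxy-4-methoxyphenyl)piperidine-1-carboxylate; 15 N-iodosuccinimide
Product: 16 benzyl (R)-2-(2,6-dihydroxy-3-iodo-4-methoxyphenyl)piperidine-1-carboxylate
Conditions: NIS (1.0 equiv, slow addition), MeCN, −20 °C, dark
Reagents that add atoms: N-iodosuccinimide (compound 15), O=C1CCC(=O)N1I
Why: Electrophilic aromatic iodination at one of the two equivalent ring C–H positions (each ortho and para to a hydroxyl) proceeds under neutral conditions, which spare the benzylic carbamate stereocentre that strong acid would be expected to ionise, and one equivalent of reagent limits diiodination.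

Step 8
Reactants: 16 benzyl (R)-2-(2,6-dihydroxy-3-iodo-4-methoxyphenyl)piperidine-1-carboxylate; 17 phenylacetylene; 18 carbon monoxide
Product: 20 benzyl (R)-2-(7-hydroxy-5-methoxy-4-oxo-2-phenyl-4H-chromen-8-yl)piperidine-1-carboxylate, via alkynyl ketone 19 (not isolated)
Conditions: PdCl2(PPh3)2 (5 mol%), phenylacetylene (1.5 equiv), CO (5 bar), Et2NH, 60 °C
Reagents that add atoms: phenylacetylene (compound 17), C#Cc1ccccc1; carbon monoxide (compound 18), [C-]#[O+]
Why: Carbonylative Sonogashira coupling of the ortho-iodophenol should give the ortho-hydroxyaryl alkynyl ketone, which in the secondary amine closes ring C by 6-endo-dig oxa-Michael cyclisation through the only hydroxyl adjacent to the acyl group, again without acid.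

Step 9
Reactants: 20 benzyl (R)-2-(7-hydroxy-5-methoxy-4-oxo-2-phenyl-4H-chromen-8-yl)piperidine-1-carboxylate
Product: 21 (R)-7-hydroxy-5-methoxy-2-phenyl-8-(piperidin-2-yl)-4H-chromen-4-one
Conditions: H2 (1 atm), Pd/C (10 wt% Pd), MeOH/EtOAc, rt
Reagents that add atoms: none
Why: Hydrogenolysis of the benzyl carbamate and spontaneous decarboxylation release the secondary amine at room temperature, conditions under which the cross-conjugated pyranone double bond and the benzylic C–N bond should stay intact and the stereocentre is not touched.

Compound list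
1 | 5-methoxyresorcinol | COc1cc(O)cc(O)c1 | starting material
2 | chloromethyl methyl ether | COCCl | starting material
3 | 1-methoxy-3,5-bis(methoxymethoxy)benzene | COCOc1cc(OC)cc(OCOC)c1 | intermediate
4 | 1-bromo-5-chloropentane | ClCCCCCBr | starting material
5 | [4-methoxy-2,6-bis(methoxymethoxy)phenyl]lithium | [Li]c1c(OCOC)cc(OC)cc1OCOC | intermediate
6 | 2-(5-chloropentyl)-5-methoxy-1,3-bis(methoxymethoxy)benzene | ClCCCCCc1c(OCOC)cc(OC)cc1OCOC | intermediate
7 | sodium azide | [N-]=[N+]=[N-].[Na+] | starting material
8 | 2-(5-azidopentyl)-5-methoxy-1,3-bis(methoxymethoxy)benzene | [N-]=[N+]=NCCCCCc1c(OCOC)cc(OC)cc1OCOC | intermediate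
9 | benzyl chloroformate | O=C(Cl)OCc1ccccc1 | starting material
10 | 5-[4-methoxy-2,6-bis(methoxymethoxy)phenyl]pentan-1-amine | NCCCCCc1c(OCOC)cc(OC)cc1OCOC | intermediate
11 | benzyl N-[5-[4-methoxy-2,6-bis(methoxymethoxy)phenyl]pentyl]carbamate | O=C(NCCCCCc1c(OCOC)cc(OC)cc1OCOC)OCc1ccccc1 | intermediate
12 | benzyl N-[5-(2,6-dihydroxy-4-methoxyphenyl)pentyl]carbamate | COc1cc(O)c(CCCCCNC(=O)OCc2ccccc2)c(O)c1 | intermediate
13 | benzyl N-[5-(2-hydroxy-4-methoxy-6-oxocyclohexa-2,4-dien-1-ylidene)pentyl]carbamate | COC1=CC(=O)C(=CCCCCNC(=O)OCc2ccccc2)C(O)=C1 | intermediate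
14 | benzyl (R)-2-(2,6-dihydroxy-4-methoxyphenyl)piperidine-1-carboxylate | COc1cc(O)c([C@H]2CCCCN2C(=O)OCc2ccccc2)c(O)c1 | intermediate
15 | N-iodosuccinimide | O=C1CCC(=O)N1I | starting material
16 | benzyl (R)-2-(2,6-dihydroxy-3-iodo-4-methoxyphenyl)piperidine-1-carboxylate | COc1cc(O)c([C@H]2CCCCN2C(=O)OCc2ccccc2)c(O)c1I | intermediate
17 | phenylacetylene | C#Cc1ccccc1 | starting material
18 | carbon monoxide | [C-]#[O+] | starting material
19 | benzyl (R)-2-[2,6-dihydroxy-4-methoxy-3-(3-phenylprop-2-ynoyl)phenyl]piperidine-1-carboxylate | COc1cc(O)c([C@H]2CCCCN2C(=O)OCc2ccccc2)c(O)c1C(=O)C#Cc1ccccc1 | intermediate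
20 | benzyl (R)-2-(7-hydroxy-5-methoxy-4-oxo-2-phenyl-4H-chromen-8-yl)piperidine-1-carboxylate | COc1cc(O)c([C@H]2CCCCN2C(=O)OCc2ccccc2)c2oc(-c3ccccc3)cc(=O)c12 | intermediate
21 | (R)-7-hydroxy-5-methoxy-2-phenyl-8-(piperidin-2-yl)-4H-chromen-4-one | COc1cc(O)c([C@H]2CCCCN2)c2oc(-c3ccccc3)cc(=O)c12 | target

Total step count: 9. Longest linear sequence: 9 steps (compound 1 to compound 21).

Steps most likely to fail

Step 6 (the proposed new method). The anode may oxidise the ring along other channels, such as phenol coupling at the free ring positions or a second oxidation of the product. The very reactive methide may also cyclise without the acid and so erode the enantioselectivity, or the acid may reopen the benzylic C–N bond and racemise the product. The fallback uses known tert-butanesulfinamide auxiliary chemistry; it sets out from compound 3 and returns to the route at compound 14.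
- Swern oxidation of 5-chloropentan-1-ol would give 5-chloropentanal F1.
- Condensation of F1 with (R)-2-methylpropane-2-sulfinamide (CuSO4, CH2Cl2) would give (R,E)-N-(5-chloropentylidene)-2-methylpropane-2-sulfinamide F2.
- Compound 3 would be lithiated as in step 2, and aryllithium 5 transmetalated with MgBr2·OEt2 to [4-methoxy-2,6-bis(methoxymethoxy)phenyl]magnesium bromide F3.
- Addition of F3 to F2 in toluene at −48 °C should give (R)-N-[(1R)-5-chloro-1-[4-methoxy-2,6-bis(methoxymethoxy)phenyl]pentyl]-2-methylpropane-2-sulfinamide F4. The magnesium-bridged six-membered chair transition state is expected to lead from the R auxiliary to the R carbon centre; the S auxiliary would be used if the opposite sense were found.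
- KN(SiMe3)2 in THF would close the ring by intramolecular N-alkylation to (R)-1-[(R)-tert-butylsulfinyl]-2-[4-methoxy-2,6-bis(methoxymethoxy)phenyl]piperidine F5.
- HCl in MeOH at or below rt would remove the sulfinyl group and both MOM ethers to leave (R)-2-(2,6-dihydroxy-4-methoxyphenyl)piperidine F6, kept as its hydrochloride.
- CbzCl with aqueous NaHCO3 at 0 °C would acylate F6 on nitrogen to give 14.

Step 8. Direct, non-carbonylative coupling (leading on to a benzofuran), aminocarbonylation by the amine solvent, 5-exo closure to the aurone or protodeiodination of the electron-rich iodide may compete. The fallback replaces the carbonylation by a stepwise acylation; it sets out from compound 16 and returns at compound 20.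
- Stille coupling of 16 with tributyl(1-ethoxyvinyl)stannane (Pd(PPh3)4, toluene, 80 °C) would give benzyl (R)-2-[3-(1-ethoxyvinyl)-2,6-dihydroxy-4-methoxyphenyl]piperidine-1-carboxylate F7.
- Hydrolysis of the enol ether on wet silica or with dilute oxalic acid would give benzyl (R)-2-(3-acetyl-2,6-dihydroxy-4-methoxyphenyl)piperidine-1-carboxylate F8.
- Treatment of F8 with LiN(SiMe3)2 (4 equiv, THF, −78 °C) and one equivalent of benzoyl chloride would C-acylate the enolate in a crossed Claisen condensation to benzyl (R)-2-[2,6-dihydroxy-4-methoxy-3-(3-oxo-3-phenylpropanoyl)phenyl]piperidine-1-carboxylate F9.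
- Cyclodehydration with catalytic p-toluenesulfonic acid monohydrate in toluene at 60 °C, on a ring now deactivated by the acyl group, would give 20.

Step 2. Alkylation of the di-ortho-substituted aryllithium may be slow, so that E2 elimination of the dihalide, lithium–halogen exchange or protonation of the aryllithium takes over. The fallback forms the aryl–alkyl bond by cross-coupling and brings the nitrogen in already protected; it sets out from compound 3 and returns at compound 11, so steps 3 and 4 are bypassed.
- Lithiation of 3 as before and quenching with iodine would give 2-iodo-5-methoxy-1,3-bis(methoxymethoxy)benzene F10.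
- Pent-4-en-1-amine and compound 9 (aqueous NaHCO3) would give benzyl pent-4-en-1-ylcarbamate F11.
- Hydroboration of F11 with 9-borabicyclo[3.3.1]nonane in THF would give benzyl N-[5-(9-borabicyclo[3.3.1]nonan-9-yl)pentyl]carbamate F12.
- B-alkyl Suzuki–Miyaura coupling of F12 with F10 ([1,1'-bis(diphenylphosphino)ferrocene]palladium dichloride, K3PO4, THF/DMF/H2O, 60 °C) would give 11.

Further compounds
F1 | step 6 | 5-chloropentanal | O=CCCCCCl
F2 | step 6 | (R,E)-N-(5-chloropentylidene)-2-methylpropane-2-sulfinamide | CC(C)(C)[S@@](=O)/N=C/CCCCCl
F3 | step 6 | [4-methoxy-2,6-bis(methoxymethoxy)phenyl]magnesium bromide | COCOc1cc(OC)cc(OCOC)c1[Mg]Br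
F4 | step 6 | (R)-N-[(1R)-5-chloro-1-[4-methoxy-2,6-bis(methoxymethoxy)phenyl]pentyl]-2-methylpropane-2-sulfinamide | CC(C)(C)[S@@](=O)N[C@H](CCCCCl)c1c(OCOC)cc(OC)cc1OCOC
F5 | step 6 | (R)-1-[(R)-tert-butylsulfinyl]-2-[4-methoxy-2,6-bis(methoxymethoxy)phenyl]piperidine | CC(C)(C)[S@@](=O)N1CCCC[C@@H]1c1c(OCOC)cc(OC)cc1OCOC
F6 | step 6 | (R)-2-(2,6-dihydroxy-4-methoxyphenyl)piperidine | COc1cc(O)c([C@H]2CCCCN2)c(O)c1
F7 | step 8 | benzyl (R)-2-[3-(1-ethoxyvinyl)-2,6-dihydroxy-4-methoxyphenyl]piperidine-1-carboxylate | CCOC(=C)c1c(OC)cc(O)c([C@H]2CCCCN2C(=O)OCc2ccccc2)c1O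
F8 | step 8 | benzyl (R)-2-(3-acetyl-2,6-dihydroxy-4-methoxyphenyl)piperidine-1-carboxylate | COc1cc(O)c([C@H]2CCCCN2C(=O)OCc2ccccc2)c(O)c1C(C)=O
F9 | step 8 | benzyl (R)-2-[2,6-dihydroxy-4-methoxy-3-(3-oxo-3-phenylpropanoyl)phenyl]piperidine-1-carboxylate | COc1cc(O)c([C@H]2CCCCN2C(=O)OCc2ccccc2)c(O)c1C(=O)CC(=O)c1ccccc1
F10 | step 2 | 2-iodo-5-methoxy-1,3-bis(methoxymethoxy)benzene | COCOc1cc(OC)cc(OCOC)c1I
F11 | step 2 | benzyl pent-4-en-1-ylcarbamate | C=CCCCNC(=O)OCc1ccccc1
F12 | step 2 | benzyl N-[5-(9-borabicyclo[3.3.1]nonan-9-yl)pentyl]carbamate | O=C(NCCCCCB1C2CCCC1CCC2)OCc1ccccc1
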